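I read the slope first. A closed, stirred flask takes gas from a held gas phase into solution, where it meets the substrate, and two earlier runs show how the target rises and falls.

the same everywhere: gas phase 6.1 mM (held)
- cedar: substrate 10 mM; run made earlier
- birch: substrate 15 mM; run made earlier
- flask: substrate 20 mM; time 80 min

| run | time / min | target / % |
|---|---|---|
| cedar | 5.00 | 32.4 |
| cedar | 8.00 | 40.3 |
| cedar | 12.0 | 42.0 |
| cedar | 20.0 | 38.8 |
| cedar | 30.0 | 33.5 |
| cedar | 40.0 | 31.9 |
| cedar | 60.0 | 26.4 |
| birch | 10.0 | 39.5 |
| birch | 20.0 | 38.4 |
| birch | 30.0 | 34.3 |
| birch | 40.0 | 28.8 |
| birch | 50.0 | 26.6 |
| birch | 60.0 | 23.1 |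

(scatter of a reading: 1 percentage point)

- at the start none of the gas is dissolved
- on the list of suspects stand: gas phase <-> dissolved gas; substrate + dissolved gas -> target; substrate -> side product; target <-> isomer of the product; dissolved gas -> decomposed reagent

- the target standing at 80 min, as a percentage of the substrate charged
- concentration of dissolved gas in solution at 8.0 min, in percent of saturation
- the change that raises the amount of target at 80 min, in percent of the substrate charged most ("none" if none brings more than 2 percentage points) (Saturday's / Monday's / none)
- amount of target at 80 min, in percent of the substrate charged, after Monday's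

- Saturday's: doubling the transfer coefficient of the gas phase, all else as stated
- Monday's: doubling the saturation concentration of gas phase, all else as stated

I put the target on a logarithmic axis and pool its fall from 20.0 min to 60.0 min in cedar and from 20.0 min to 60.0 min in birch. This gives 206 min, my decade time D, the time the target takes to lose one decade.

The ladder has two rungs. The lower one is the rise: cedar reads 32.4% at 5.00 min and its highest reading is 42.0% at 12.0 min, while birch reads 39.5% at 10.0 min. The upper rung is D, longer than that peak time by a factor of 17.2. The asked 80 min is later than the cedar peak but shorter than D, so the flask should stand on the falling branch, a fraction of a decade down.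

I start from the nearest loading, birch at 60.0 min with 23.1%, and carry it forward 20.0 min. My reckoning gives 18.5%.

The forecast says 18.5% (range 15.5% to 22%) and 55% of saturation at 8.0 min. It picks Monday's change, reaching 26%, and holds that “target drains slowly at about 0.01/min, probably to the isomer”.

The flask gives 20.6% and 54.3%. Monday's change wins, adding 7.1 percentage points against 4 points for the other, and reaches 27.7%.

    gas phase ⇌ dissolved gas, rate k1*(csat - [dissolved gas]) (kL = 0.0127 /s)
    substrate + dissolved gas → target (k = 0.885 /M/s)
    substrate → side product (k = 0.00258 /s)
    target ⇌ isomer of the product (K = 2.70, k = 2.08 × 10⁻⁴ /s)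
    dissolved gas → decomposed reagent (k = 0.00847 /s)

From the flask's 29.3% at 40.0 min, D gives 18.7% at 80 min, against the 20.6% that stands there. From 20.6%, D gives 1.77% for the same flask read at 5.0 h, where the target stands at 12.1%. In the flask the ratio of forward to back rate between target and isomer, K times target over isomer, is 2.39 at 80 min. At 5.0 h it is 1.02.

(The readings were computed with made-up constants; noise was put on by code.)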